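- The pitfall in ash is to assume that the L charged keeps working at full strength and to read the slowing of D loss as a matter of D.

| setting | ash | alder | flask |
|---|---|---|---|
| D | 10 mM | 15 mM | 10 mM |
| Q | 8 mM | 8 mM | 8.00 mM |
| L | 100 µM | 100 µM | 100 µM |
| remark | the very flask that is asked about, followed so far | run made earlier |  |

- ash (time / min: X / %, D / %): 10.0: 0.8, 96.0; 20.0: 1.4, 93.7; 50.0: 4.9, 87.1; 120: 12.2, 76.1
- alder (time / h: X / %, D / %): 0.500: 2.1, 91.0; 1.33: 7.5, 82.7; 2.50: 15.2, 72.6; 4.00: 24.0, 62.9

(scatter of a reading: 0.3 percentage points)

- no earlier run changes the charge of L; that part of a forecast is a guess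

1. apparent order in L when 20% of the D are converted (percent change of the rate of making X for one percent more L charged)

- Ash is the flask asked about, and a loss proportional to D integrates to a pseudo-first-order constant k = ln(D before / D after) / time.
- In ash, k is 0.245 h⁻¹ over the first 10.0 min, but 0.116 h⁻¹ from 50.0 min to 120 min, the window in which D crosses 80.0%.
- Alder, with the same L and more D, gives 0.111 h⁻¹ across that crossing, close to ash, so I read the slowing as a change in L rather than an effect of the D charge.
- I therefore take f = 0.472 as a reading of the share of L still free in ash across that window, assuming that the slowing is pairing of L; no run changes L, so this is a guess.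
- In one extreme L stays free and every step runs on it, so time merely rescales and the order is 1.
- In the other extreme pairing is strong, free L goes as the square root of the charge, and the order is 0.5.
- Between them, if the pairing stands at balance, paired L goes as free L squared, so one percent more free L needs 2 minus f percent more charge, which gives 0.655 for the pairing order, the percent of extra free L for one percent of extra L charged.
- The forecast gives 0.6, with range 0.3 to 1.05, leaning towards the case where “only the first step uses L”, whereas I let every step run on free L.
- The flask gives 0.76, higher than my 0.655.

    Q + L + J → L + X (k = 30000 L² mol⁻² min⁻¹)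
    D + L ⇌ L + J (K = 1.10, k = 40.0 L mol⁻¹ min⁻¹)
    2 L ⇌ Z (K = 11000 L mol⁻¹, k = 93.0 L mol⁻¹ min⁻¹)

- Here J is the intermediate and Z the off-cycle pair of L. The forward pairing of L has a first half-life of 0.896 h, shorter than the 1.54 h at which 20% of the D is converted, and at that moment Z holds 48.2% of the catalyst.

The earlier runs and the new flask were generated by integration with made-up constants, noise included.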